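**Retrosynthetic overview**
- Target ⇒ methanol ring-opening of a tricyclic aryl lactone ⇒ C8–C bond and side-chain stereocentre by a carbene-catalysed [3+3] annulation (new) of the 6-prenyl cis-chromanone with (E)-hex-2-enal.
- 6-Prenyl chromanone ⇒ aromatic Claisen rearrangement, steered to C6 by the 5-OH···O=C chelate, of the 7-O-(1,1-dimethylallyl) ether ⇒ Pd O-allylation of cis-5,7-dihydroxy-2,3-dimethylchromanone.
- cis-Chromanone ⇒ quinine-catalysed asymmetric oxa-Michael closure (sets C2 and C3, the first stereocentres) of 2-tigloylphloroglucinol ⇒ Friedel–Crafts acylation of phloroglucinol.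
- Ring order: the arene is bought; the pyranone ring is closed first (step 2); the lactone ring is formed last and opened in the same flask.

Assumption: (−)-quinine is taken to give the 2R series as it does with o-tigloylphenols of the coumarin class, and the triazolium antipode named in step 6 is taken to open the β-Re face of the acyl azolium; if the first run shows the other sense, the mirror-image salt (also sold) is used and nothing else changes.

**Step 1**
Reactants: 1 phloroglucinol (benzene-1,3,5-triol, anhydrous); 2 tigloyl chloride [(E)-2-methylbut-2-enoyl chloride]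
Product: 3 (E)-2-methyl-1-(2,4,6-trihydroxyphenyl)but-2-en-1-one
Conditions: AlCl3 (3.5 equiv), PhNO2/CH2Cl2, 0 °C → rt; ice/1 M HCl, cold work-up; any cyclised racemic chromanone removed on silica
Reagents that add atoms: tigloyl chloride, C/C=C(\C)C(=O)Cl
Why: Friedel–Crafts C-acylation of the symmetric triphenol gives a single mono-ketone, and the aluminium chelate of the product plus a cold acidic quench keep the enone open, as in tigloylations of dihydroxycoumarins; no stereocentre is formed.

**Step 2**
Reactants: 3 (E)-2-methyl-1-(2,4,6-trihydroxyphenyl)but-2-en-1-one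
Product: 4 (2R,3S)-5,7-dihydroxy-2,3-dimethylchroman-4-one (cis)
Conditions: (−)-quinine (15 mol%), PhCl (minimum THF to dissolve), 10–15 °C, 24–48 h; recrystallise to raise ee
Reagents that add atoms: none
Why: Cinchona-alkaloid-catalysed asymmetric intramolecular oxa-Michael addition (6-endo): the quinuclidine nitrogen ion-pairs with one of the two equivalent ortho-phenols while the C9-OH binds the enone, so oxygen adds to the β-face that gives 2R, and kinetic protonation of the enol inside the ion pair gives the cis (3S) isomer.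

**Step 3**
Reactants: 5 2-methylbut-3-en-2-ol; 6 di-tert-butyl dicarbonate
Product: 8 tert-butyl 2-methylbut-3-en-2-yl carbonate, via lithium 2-methylbut-3-en-2-olate 7 (not isolated)
Conditions: n-BuLi (1.05 equiv), THF, −78 → 0 °C; then Boc2O, 0 °C → rt; H2O
Reagents that add atoms: di-tert-butyl dicarbonate, CC(C)(C)OC(=O)OC(=O)OC(C)(C)C
Why: Alkoxycarbonylation of the lithium tert-alkoxide with Boc2O is the standard route to this mixed carbonate; no stereocentre is involved.

**Step 4**
Reactants: 4 (2R,3S)-5,7-dihydroxy-2,3-dimethylchroman-4-one; 8 tert-butyl 2-methylbut-3-en-2-yl carbonate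
Product: 9 (2R,3S)-5-hydroxy-2,3-dimethyl-7-[(2-methylbut-3-en-2-yl)oxy]chroman-4-one
Conditions: Pd(PPh3)4 (5 mol%), 8 (1.2 equiv), 4 Å MS, THF, 0–5 °C; filtration through neutral alumina
Reagents that add atoms: tert-butyl 2-methylbut-3-en-2-yl carbonate, CC(C)(C)OC(=O)OC(C)(C)C=C
Why: Pd-catalysed decarboxylative allylic etherification (Tsuji–Trost O-allylation): the tert-butoxide released on ionisation deprotonates only the acidic, non-chelated 7-OH, and the phenoxide attacks the substituted terminus of the π-allyl complex under kinetic control to give the tertiary ether; the chelated 5-OH and the C2/C3 centres are untouched.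

**Step 5**
Reactants: 9 (2R,3S)-5-hydroxy-2,3-dimethyl-7-[(2-methylbut-3-en-2-yl)oxy]chroman-4-one
Product: 10 (2R,3S)-5,7-dihydroxy-2,3-dimethyl-6-(3-methylbut-2-en-1-yl)chroman-4-one
Conditions: PhMe (degassed), 115 °C, sealed tube, 6 h
Reagents that add atoms: none
Why: Aromatic Claisen [3,3] rearrangement: the 5-OH···O=C4 chelate fixes the C4a=C5/C6=C7 Kekulé form, so the allyl terminus migrates to C6 (as 4-allyloxy-2-hydroxyaryl ketones rearrange to the carbon between the two oxygens), the tertiary ether delivers the normal prenyl group, and the neutral conditions leave the cis C2/C3 pair intact.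

**Step 6**
Reactants: 10 (2R,3S)-5,7-dihydroxy-2,3-dimethyl-6-(3-methylbut-2-en-1-yl)chroman-4-one; 11 (E)-hex-2-enal; 12 methanol
Product: 14 methyl (3R)-3-[(2R,3S)-5,7-dihydroxy-2,3-dimethyl-6-(3-methylbut-2-en-1-yl)-4-oxo-3,4-dihydro-2H-chromen-8-yl]hexanoate, via tricyclic aryl lactone 13 (not isolated)
Conditions: (5aS,10bR)-N-mesityl aminoindanol-derived triazolium chloride (10 mol%), i-Pr2NEt (30 mol%), 3,3',5,5'-tetra-tert-butyldiphenoquinone (DQ, 1.1 equiv), 11 (1.3 equiv), 4 Å MS, PhMe/THF 4:1, 0 °C → rt; then MeOH (excess), rt, 2–4 h; AcOH quench, evaporation below 30 °C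
Reagents that add atoms: (E)-hex-2-enal, CCC/C=C/C=O; methanol, CO
Why: Proposed new method: the chiral triazolylidene and DQ turn 11 into the α,β-unsaturated acyl azolium; the 7-phenoxide of 10 (a vinylogous acid) adds through C8, its only free ring carbon, to the β-Re face in a dearomatising Michael step (or O-acylation then [3,3] through the same face); re-aromatisation and O-acylation by the 7-OH release the carbene and give lactone 13, whose activated aryl-ester bond is then opened by MeOH under the same carbene/amine (transesterification) to leave the methyl ester and the free 7-OH; the C8–C bond and the (R) side-chain centre are catalyst-controlled because C2/C3 are remote; the closest known chemistry is the carbene-catalysed oxidative [3+3] annulation of enals or ynals with 1,3-dicarbonyls, kojic acids and naphthols, not yet shown on an unprotected, fully substituted acylphloroglucinol-type chromanone or coupled to in-flask methanolysis.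

**Compound list**
1 | phloroglucinol (benzene-1,3,5-triol) | Oc1cc(O)cc(O)c1 | starting material
2 | tigloyl chloride, (E)-2-methylbut-2-enoyl chloride | C/C=C(\C)C(=O)Cl | starting material
3 | (E)-2-methyl-1-(2,4,6-trihydroxyphenyl)but-2-en-1-one | C/C=C(\C)C(=O)c1c(O)cc(O)cc1O | intermediate
4 | (2R,3S)-5,7-dihydroxy-2,3-dimethylchroman-4-one (cis) | Oc1cc(O)c2c(c1)O[C@H](C)[C@H](C)C2=O | intermediate
5 | 2-methylbut-3-en-2-ol | CC(C)(O)C=C | starting material
6 | di-tert-butyl dicarbonate | CC(C)(C)OC(=O)OC(=O)OC(C)(C)C | starting material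
7 | lithium 2-methylbut-3-en-2-olate (not isolated) | [Li+].[O-]C(C)(C)C=C | intermediate
8 | tert-butyl 2-methylbut-3-en-2-yl carbonate | CC(C)(C)OC(=O)OC(C)(C)C=C | intermediate
9 | (2R,3S)-5-hydroxy-2,3-dimethyl-7-[(2-methylbut-3-en-2-yl)oxy]chroman-4-one | C=CC(C)(C)Oc1cc(O)c2c(c1)O[C@H](C)[C@H](C)C2=O | intermediate
10 | (2R,3S)-5,7-dihydroxy-2,3-dimethyl-6-(3-methylbut-2-en-1-yl)chroman-4-one | c1c(O)c(CC=C(C)C)c(O)c2c1O[C@H](C)[C@H](C)C2=O | intermediate
11 | (E)-hex-2-enal | CCC/C=C/C=O | starting material
12 | methanol | CO | starting material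
13 | (2R,3S,10R)-5-hydroxy-2,3-dimethyl-6-(3-methylbut-2-en-1-yl)-10-propyl-2,3,9,10-tetrahydro-4H,8H-pyrano[2,3-f]chromene-4,8-dione (dihydrocoumarin-type lactone between the 7-O and C8 of the chromanone; not isolated) | CCC[C@@H]1CC(=O)Oc2c(CC=C(C)C)c(O)c3c(c21)O[C@H](C)[C@H](C)C3=O | intermediate
14 | methyl (3R)-3-[(2R,3S)-5,7-dihydroxy-2,3-dimethyl-6-(3-methylbut-2-en-1-yl)-4-oxo-3,4-dihydro-2H-chromen-8-yl]hexanoate | CCC[C@H](CC(=O)OC)c1c(O)c(CC=C(C)C)c(O)c2c1O[C@H](C)[C@H](C)C2=O | target

**Step count**
Total steps: 6. Longest linear sequence: 5 (steps 1 → 2 → 4 → 5 → 6); step 3 is a one-step side branch.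

**Steps most likely to fail**

Step 6 (the new annulation). The acyl-deactivated phenoxide may be too weak a carbon nucleophile for the acyl azolium, may stop at the O-hexenoyl ester, or may give poor diastereocontrol. The fallback uses known iminium-ion catalysis, sets out from 10 and comes back at 13. Compounds 10 and 11 are treated with (S)-α,α-diphenylprolinol trimethylsilyl ether (20 mol%) and PhCO2H in PhMe at 0 °C. Friedel–Crafts-type conjugate addition at C8 (the (S)-catalyst opens the β-Re face of the aliphatic enal) and hemiacetal formation with the 7-OH give the lactol (2R,3S,10R)-5,8-dihydroxy-2,3-dimethyl-6-(3-methylbut-2-en-1-yl)-10-propyl-2,3,9,10-tetrahydro-4H,8H-pyrano[2,3-f]chromen-4-one F1 as an anomer mixture. Fetizon oxidation (Ag2CO3 on Celite, PhMe, 80 °C) gives lactone 13, here isolated, which is opened to 14 with MeOH and catalytic Et3N at 0 °C as in the second stage of step 6.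

Step 5 (Claisen regiochemistry). Migration to C8 instead of C6, or loss of isoprene back to 4, would cost material and give an isomer that is hard to remove. The fallback anchors the allyl group on O5, whose only free ortho carbon is C6; it sets out from 4 and comes back at 10. The 7-OH is silylated (TIPSCl, imidazole, DMF, 0 °C) to (2R,3S)-5-hydroxy-2,3-dimethyl-7-[(triisopropylsilyl)oxy]chroman-4-one F2. Pd-catalysed tert-prenylation of the remaining 5-OH with 8 (Pd(PPh3)4, THF, rt) gives (2R,3S)-2,3-dimethyl-5-[(2-methylbut-3-en-2-yl)oxy]-7-[(triisopropylsilyl)oxy]chroman-4-one F3. Claisen rearrangement (Eu(fod)3 10 mol%, CHCl3, 60 °C) gives (2R,3S)-5-hydroxy-2,3-dimethyl-6-(3-methylbut-2-en-1-yl)-7-[(triisopropylsilyl)oxy]chroman-4-one F4, and Et3N·3HF in THF at 0 °C frees 10.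

Step 2 (asymmetric oxa-Michael on the free triol). Poor solubility in PhCl and a racemic background closure could erode ee and the cis/trans ratio. The fallback replaces asymmetric catalysis by resolution; it sets out from 3 and comes back at 4. Compound 3 is closed with catalytic Et3N in PhCl at 0 °C to the racemic chromanone: the cis pair is 4 with its mirror image (2S,3R)-5,7-dihydroxy-2,3-dimethylchroman-4-one F5, and the trans pair is (2R,3R)-5,7-dihydroxy-2,3-dimethylchroman-4-one F6 with (2S,3S)-5,7-dihydroxy-2,3-dimethylchroman-4-one F7. The cis racemate is separated from the trans on silica and resolved by preparative chiral SFC (amylose carbamate phase); only 4 is carried on.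

**Further compounds**
F1 | step 6 | (2R,3S,10R)-5,8-dihydroxy-2,3-dimethyl-6-(3-methylbut-2-en-1-yl)-10-propyl-2,3,9,10-tetrahydro-4H,8H-pyrano[2,3-f]chromen-4-one (lactol, both anomers) | CCC[C@@H]1CC(O)Oc2c(CC=C(C)C)c(O)c3c(c21)O[C@H](C)[C@H](C)C3=O
F2 | step 5 | (2R,3S)-5-hydroxy-2,3-dimethyl-7-[(triisopropylsilyl)oxy]chroman-4-one | CC(C)[Si](Oc1cc(O)c2c(c1)O[C@H](C)[C@H](C)C2=O)(C(C)C)C(C)C
F3 | step 5 | (2R,3S)-2,3-dimethyl-5-[(2-methylbut-3-en-2-yl)oxy]-7-[(triisopropylsilyl)oxy]chroman-4-one | CC(C)[Si](Oc1cc(OC(C)(C)C=C)c2c(c1)O[C@H](C)[C@H](C)C2=O)(C(C)C)C(C)C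
F4 | step 5 | (2R,3S)-5-hydroxy-2,3-dimethyl-6-(3-methylbut-2-en-1-yl)-7-[(triisopropylsilyl)oxy]chroman-4-one | c1c(O[Si](C(C)C)(C(C)C)C(C)C)c(CC=C(C)C)c(O)c2c1O[C@H](C)[C@H](C)C2=O
F5 | step 2 | (2S,3R)-5,7-dihydroxy-2,3-dimethylchroman-4-one | Oc1cc(O)c2c(c1)O[C@@H](C)[C@@H](C)C2=O
F6 | step 2 | (2R,3R)-5,7-dihydroxy-2,3-dimethylchroman-4-one | Oc1cc(O)c2c(c1)O[C@H](C)[C@@H](C)C2=O
F7 | step 2 | (2S,3S)-5,7-dihydroxy-2,3-dimethylchroman-4-one | Oc1cc(O)c2c(c1)O[C@@H](C)[C@H](C)C2=O
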